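The plan rests on closing last the second tetrahydrofuran ring of the furofuran (C1–C5–C6–O7–C8, 3,7-dioxabicyclo[3.3.0]octane numbering), whose C6 holds the dihydrobenzofuran aryl (ring B) endo, a kinetic arrangement. One operation forges O7–C6 and C5–C6: Me3SiOTf attaches the ring B acetal carbon to the primary hydroxyl of a cis-2-aryl-3-hydroxymethyl-2,3-dihydrofuran (ring A already endo on C2), and the tethered oxocarbenium ion is trapped by the enol ether carbon, which sets C4, C5 and C6. Both phenols and the primary alcohol travel as silyl ethers, so only an ionic reduction at C4 and one fluoride treatment follow and no hydrogenolysis comes near the benzylic C–O bonds.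

Key step: step 13

Assumption (step 5): the lipase is taken to acetylate the (2R,3R)-alcohol faster; if the preference is the reverse, the acetate fraction is the wanted series and is released with K2CO3/MeOH.
Assumption (step 10): the R-configured tert-leucinate catalyst is expected to give the (2S,3R)-cis ester, by analogy with the sense of induction of this catalyst family; the mirror-image catalyst is used if the first run shows the opposite sense.
Remark: compounds 4–6 are racemic and are drawn as the enantiomer that leads on; enol ethers 5–7 and acetals 11–18 are purified on triethylamine-deactivated silica; any minor enantiomer of 7 or 16 becomes a diastereomer in step 13 and should be removable there.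

Step 1
Reactants: 1 vanillin
Product: 2 3-methoxy-4-(triisopropylsilyloxy)benzaldehyde
Conditions: iPr3SiCl, imidazole, DMF, 25 °C
Reagents that add atoms: chlorotriisopropylsilane, CC(C)[Si](Cl)(C(C)C)C(C)C
Why: Standard silylation of a phenol; the bulky triisopropylsilyl ether should withstand the amide base, hydride, pyrolysis and Lewis acids to come and leaves with fluoride at the end.

Step 2
Reactants: 2 3-methoxy-4-(triisopropylsilyloxy)benzaldehyde; 3 methyl (E)-4-bromobut-2-enoate
Product: 4 rac-methyl (E)-3-[(2R,3R)-3-(3-methoxy-4-triisopropylsilyloxyphenyl)oxiran-2-yl]prop-2-enoate (trans-oxirane)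
Conditions: LiN(iPr)2 added to 2 + 3, THF, −78 → 0 °C
Reagents that add atoms: none
Why: Vinylogous Darzens condensation: γ-deprotonation of 3 gives a bromo dienolate whose bromine-bearing carbon adds to the non-enolisable aldehyde and the alkoxide closes the oxirane by displacing bromide; the oxirane stereocentres do not matter because both are erased in step 3.

Step 3
Reactants: 4 rac-trans-vinyl oxirane
Product: 5 rac-methyl (2S,3R)-2-(3-methoxy-4-triisopropylsilyloxyphenyl)-2,3-dihydrofuran-3-carboxylate (cis)
Conditions: flash vacuum pyrolysis, 500 °C, 0.01 mbar (inlet about 170 °C)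
Reagents that add atoms: none
Why: Vinyl oxirane to dihydrofuran rearrangement: thermal conrotatory C–C opening gives a carbonyl ylide that closes by a disrotatory six-electron 1,5-electrocyclisation onto the E-enoate terminus, placing aryl and ester cis (C2, C3), and the short gas-phase contact should keep the kinetic cis ester from epimerising to trans.

Step 4
Reactants: 5 rac-cis-dihydrofuran ester
Product: 6 rac-[(2S,3S)-2-(3-methoxy-4-triisopropylsilyloxyphenyl)-2,3-dihydrofuran-3-yl]methanol (cis)
Conditions: LiAlH4, THF, −40 °C; aqueous Rochelle salt work-up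
Reagents that add atoms: none
Why: Hydride reduction of the ester, fast enough at low temperature that the C3 stereocentre next to the carbonyl is not enolised, with a basic work-up that spares the enol ether.

Step 5
Reactants: 6 rac-cis-dihydrofuran alcohol
Product: 7 [(2S,3S)-2-(3-methoxy-4-triisopropylsilyloxyphenyl)-2,3-dihydrofuran-3-yl]methanol (single enantiomer, recovered alcohol)
Conditions: immobilised lipase from Burkholderia cepacia, vinyl acetate, tBuOMe, 25 °C, stopped near half conversion
Reagents that add atoms: none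
Why: Lipase-catalysed kinetic resolution by irreversible transesterification of a primary alcohol with a β-stereocentre; one antipode is acetylated and the wanted (2S,3S)-alcohol is recovered, which fixes the absolute configuration of the later furofuran C2 and C1.

Step 6
Reactants: 2 3-methoxy-4-(triisopropylsilyloxy)benzaldehyde
Product: 8 [3-methoxy-4-(triisopropylsilyloxy)phenyl]methanol
Conditions: NaBH4, MeOH, 0 °C
Reagents that add atoms: none
Why: Borohydride reduction of the aldehyde gives the benzylic alcohol that will carry ring C.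

Step 7
Reactants: 8 [3-methoxy-4-(triisopropylsilyloxy)phenyl]methanol; 9 5-iodovanillin (4-hydroxy-3-iodo-5-methoxybenzaldehyde)
Product: 10 3-iodo-5-methoxy-4-{[3-methoxy-4-(triisopropylsilyloxy)phenyl]methoxy}benzaldehyde
Conditions: PPh3, DIAD, THF, 0 → 25 °C
Reagents that add atoms: none
Why: Mitsunobu etherification: the acidic phenol 9 is O-alkylated by the activated primary benzylic alcohol, and ring alkylation cannot compete because both ortho positions and the para position of 9 are occupied.

Step 8
Reactants: 10 aryl benzyl ether aldehyde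
Product: 11 5-(dimethoxymethyl)-1-iodo-3-methoxy-2-{[3-methoxy-4-(triisopropylsilyloxy)phenyl]methoxy}benzene
Conditions: HC(OMe)3, MeOH, PPTS (cat.), 25 °C; Et3N quench
Reagents that add atoms: trimethyl orthoformate, COC(OC)OC; methanol, CO
Why: Acid-catalysed acetalisation driven by the orthoformate; the dimethyl acetal masks the aldehyde through the carbene and hydride steps and is the electrophile needed in step 13.

Step 9
Reactants: 11 aryl iodide dimethyl acetal; 12 ethyl diazoacetate
Product: 13 ethyl 2-diazo-2-[5-(dimethoxymethyl)-3-methoxy-2-{[3-methoxy-4-(triisopropylsilyloxy)phenyl]methoxy}phenyl]acetate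
Conditions: Pd(PPh3)4 (5 mol %), Ag2CO3 (0.5 equiv), Et3N, toluene, 25 °C
Reagents that add atoms: none
Why: Palladium-catalysed cross-coupling of an aryl iodide with the C–H bond of a diazoacetate: oxidative addition to zerovalent palladium, base-assisted capture of the diazo ester with silver carbonate as iodide scavenger, and reductive elimination that leaves the diazo group in place.

Step 10
Reactants: 13 aryl diazoacetate
Product: 14 ethyl (2S,3R)-5-(dimethoxymethyl)-7-methoxy-2-[3-methoxy-4-(triisopropylsilyloxy)phenyl]-2,3-dihydro-1-benzofuran-3-carboxylate (cis)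
Conditions: Rh2(R-PTTL)4 (1 mol %), toluene, −78 °C
Reagents that add atoms: none
Why: Intramolecular 1,5 C–H insertion of a donor–acceptor rhodium carbenoid into the benzylic ether C–H bond closes the dihydrobenzofuran; dirhodium tetrakis[N-phthaloyl-(R)-tert-leucinate] belongs to the catalyst class known to give the cis-2-aryl-3-carboxylate kinetically and to select one enantiotopic benzylic hydrogen, so C2 and C3 are both set by the catalyst.

Step 11
Reactants: 14 cis-dihydrobenzofuran ester
Product: 15 [(2S,3S)-5-(dimethoxymethyl)-7-methoxy-2-[3-methoxy-4-(triisopropylsilyloxy)phenyl]-2,3-dihydro-1-benzofuran-3-yl]methanol (cis)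
Conditions: LiAlH4, THF, −40 → 0 °C
Reagents that add atoms: none
Why: Hydride reduction of the ester outruns enolisation at low temperature, so the cis relationship should survive, and neither the dimethyl acetal nor the aryl silyl ether reacts with LiAlH4.

Step 12
Reactants: 15 cis-dihydrobenzofuran alcohol
Product: 16 tert-butyl{[(2S,3S)-5-(dimethoxymethyl)-7-methoxy-2-[3-methoxy-4-(triisopropylsilyloxy)phenyl]-2,3-dihydro-1-benzofuran-3-yl]methoxy}dimethylsilane
Conditions: tBuMe2SiCl, imidazole, DMF, 25 °C
Reagents that add atoms: tert-butylchlorodimethylsilane, CC(C)(C)[Si](C)(C)Cl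
Why: Silylation of the primary alcohol, so that only the hydroxyl of 7 can enter the acetal exchange of step 13.

Step 13
Reactants: 7 (2S,3S)-cis-dihydrofuran alcohol; 16 ring B dimethyl acetal
Product: 18 (1S,2S,4S,5R,6S)-6-{(2S,3S)-3-[(tert-butyldimethylsilyloxy)methyl]-7-methoxy-2-[3-methoxy-4-(triisopropylsilyloxy)phenyl]-2,3-dihydro-1-benzofuran-5-yl}-4-methoxy-2-[3-methoxy-4-(triisopropylsilyloxy)phenyl]-3,7-dioxabicyclo[3.3.0]octane (rings A and B endo; 4-methoxy exo), via mixed acetal 17 (not isolated)
Conditions: 7 (1.2 equiv), Me3SiOTf (1.1 equiv), CH2Cl2, −78 °C; Et3N quench at −78 °C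
Reagents that add atoms: none
Why: Me3SiOTf ionises 16 to an aryl-stabilised methoxycarbenium ion that the primary hydroxyl of 7 intercepts (mixed acetal 17, bond O7–C6); a second ionisation expels the remaining methoxy group as Me3SiOMe, the enol ether carbon C5 adds to the tethered cation carbon C6, and the C4 oxocarbenium ion so formed takes methoxide back from Me3SiOMe. The closest known reaction type is the Prins-type (Mukaiyama-like) addition of an enol ether to an acetal-derived oxocarbenium ion, in the intramolecular form known to turn cis-2-aryl-3-hydroxymethyl-2,3-dihydrofurans and aryl aldehyde acetals into endo,endo-furofuran acetals. The ring C1–C5–C6–O7–C8 closes in a 5-(enolexo)-endo-trig mode: the nucleophilic C5=C4 bond stays outside and the C6=O7 bond inside the new ring, which the short C8 tether and the strongly polarised cation permit. C5 is controlled by C1, because C8 holds the cation on the face of the dihydrofuran that also bears ring A and so enforces cis fusion; C6 is controlled by the geometry of the cation, the E ion (ring B anti to C8) closing through the compact synclinal envelope in which C6=O7 lies over the C1–C5 bond and ring B ends on the concave side; C4 is controlled by the bicyclic shape, methoxide entering from the convex face, and is erased in step 14. The step needs kinetic endo placement of ring B at C6 with no re-ionisation of the benzylic C6–O7, C2–O3 or dihydrobenzofuran C2–O1 bonds, and this is secured by the preset cis relationship in 7, by silyloxy instead of alkoxy para donors on rings A and C, and by reaction at −78 °C with a cold amine quench.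

Step 14
Reactants: 18 bis-endo 4-methoxy furofuran acetal
Product: 19 (1S,2S,5S,6S)-6-{(2S,3S)-3-[(tert-butyldimethylsilyloxy)methyl]-7-methoxy-2-[3-methoxy-4-(triisopropylsilyloxy)phenyl]-2,3-dihydro-1-benzofuran-5-yl}-2-[3-methoxy-4-(triisopropylsilyloxy)phenyl]-3,7-dioxabicyclo[3.3.0]octane
Conditions: Et3SiH (3 equiv), BF3·OEt2 (1.5 equiv), CH2Cl2, −78 °C; Et3N then aqueous NaHCO3 at −78 °C
Reagents that add atoms: none
Why: Ionic hydrogenation of a cyclic O,O-acetal: BF3, acting as a regenerated promoter, removes the exo methoxy group at C4, the only acetal centre and so the most easily ionised C–O bond at −78 °C, and Et3SiH reduces the oxocarbenium ion to CH2, creating no stereocentre.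

Step 15
Reactants: 19 tris-silyl furofuran
Product: 20 4-[(1S,2S,5S,6S)-6-[(2S,3S)-2-(4-hydroxy-3-methoxyphenyl)-3-(hydroxymethyl)-7-methoxy-2,3-dihydro-1-benzofuran-5-yl]-3,7-dioxabicyclo[3.3.0]octan-2-yl]-2-methoxyphenol (CNP0303197.1)
Conditions: Bu4NF (4 equiv), AcOH (4 equiv), THF, 0 → 25 °C
Reagents that add atoms: none
Why: Fluoride-induced desilylation cleaves the two aryl triisopropylsilyl ethers and the primary tert-butyldimethylsilyl ether in one operation under acetic acid buffering, conditions that should leave the acid-sensitive bis-endo benzylic ethers and the cis-dihydrobenzofuran untouched.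

Compound list
1 | vanillin (4-hydroxy-3-methoxybenzaldehyde) | COc1cc(C=O)ccc1O | starting material
2 | 3-methoxy-4-(triisopropylsilyloxy)benzaldehyde | COc1cc(C=O)ccc1O[Si](C(C)C)(C(C)C)C(C)C | intermediate
3 | methyl (E)-4-bromobut-2-enoate (methyl 4-bromocrotonate) | COC(=O)/C=C/CBr | starting material
4 | rac-methyl (E)-3-[(2R,3R)-3-(3-methoxy-4-triisopropylsilyloxyphenyl)oxiran-2-yl]prop-2-enoate (trans-oxirane, racemate) | COC(=O)/C=C/[C@H]1O[C@@H]1c1ccc(O[Si](C(C)C)(C(C)C)C(C)C)c(OC)c1 | intermediate
5 | rac-methyl (2S,3R)-2-(3-methoxy-4-triisopropylsilyloxyphenyl)-2,3-dihydrofuran-3-carboxylate (cis, racemate) | COc1cc([C@H]2OC=C[C@H]2C(=O)OC)ccc1O[Si](C(C)C)(C(C)C)C(C)C | intermediate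
6 | rac-[(2S,3S)-2-(3-methoxy-4-triisopropylsilyloxyphenyl)-2,3-dihydrofuran-3-yl]methanol (cis, racemate) | COc1cc([C@H]2OC=C[C@H]2CO)ccc1O[Si](C(C)C)(C(C)C)C(C)C | intermediate
7 | [(2S,3S)-2-(3-methoxy-4-triisopropylsilyloxyphenyl)-2,3-dihydrofuran-3-yl]methanol (cis, single enantiomer) | COc1cc([C@H]2OC=C[C@H]2CO)ccc1O[Si](C(C)C)(C(C)C)C(C)C | intermediate
8 | [3-methoxy-4-(triisopropylsilyloxy)phenyl]methanol | COc1cc(CO)ccc1O[Si](C(C)C)(C(C)C)C(C)C | intermediate
9 | 5-iodovanillin (4-hydroxy-3-iodo-5-methoxybenzaldehyde) | COc1cc(C=O)cc(I)c1O | starting material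
10 | 3-iodo-5-methoxy-4-{[3-methoxy-4-(triisopropylsilyloxy)phenyl]methoxy}benzaldehyde | COc1cc(C=O)cc(I)c1OCc1ccc(O[Si](C(C)C)(C(C)C)C(C)C)c(OC)c1 | intermediate
11 | 5-(dimethoxymethyl)-1-iodo-3-methoxy-2-{[3-methoxy-4-(triisopropylsilyloxy)phenyl]methoxy}benzene | COC(OC)c1cc(I)c(OCc2ccc(O[Si](C(C)C)(C(C)C)C(C)C)c(OC)c2)c(OC)c1 | intermediate
12 | ethyl diazoacetate | CCOC(=O)C=[N+]=[N-] | starting material
13 | ethyl 2-diazo-2-[5-(dimethoxymethyl)-3-methoxy-2-{[3-methoxy-4-(triisopropylsilyloxy)phenyl]methoxy}phenyl]acetate | CCOC(=O)C(=[N+]=[N-])c1cc(C(OC)OC)cc(OC)c1OCc1ccc(O[Si](C(C)C)(C(C)C)C(C)C)c(OC)c1 | intermediate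
14 | ethyl (2S,3R)-5-(dimethoxymethyl)-7-methoxy-2-[3-methoxy-4-(triisopropylsilyloxy)phenyl]-2,3-dihydro-1-benzofuran-3-carboxylate (cis) | COC(OC)c1cc(OC)c2c(c1)[C@@H](C(=O)OCC)[C@@H](c1ccc(O[Si](C(C)C)(C(C)C)C(C)C)c(OC)c1)O2 | intermediate
15 | [(2S,3S)-5-(dimethoxymethyl)-7-methoxy-2-[3-methoxy-4-(triisopropylsilyloxy)phenyl]-2,3-dihydro-1-benzofuran-3-yl]methanol (cis) | COC(OC)c1cc(OC)c2c(c1)[C@@H](CO)[C@@H](c1ccc(O[Si](C(C)C)(C(C)C)C(C)C)c(OC)c1)O2 | intermediate
16 | tert-butyldimethylsilyl ether of 15 (cis-dihydrobenzofuran-5-carbaldehyde dimethyl acetal, 2S,3S) | COC(OC)c1cc(OC)c2c(c1)[C@@H](CO[Si](C)(C)C(C)(C)C)[C@@H](c1ccc(O[Si](C(C)C)(C(C)C)C(C)C)c(OC)c1)O2 | intermediate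
17 | mixed methyl acetal in which the hydroxymethyl oxygen of 7 is bound to the benzylic acetal carbon of 16 (both epimers at that carbon) | COc1cc([C@H]2OC=C[C@H]2COC(OC)c2cc(OC)c3c(c2)[C@@H](CO[Si](C)(C)C(C)(C)C)[C@@H](c2ccc(O[Si](C(C)C)(C(C)C)C(C)C)c(OC)c2)O3)ccc1O[Si](C(C)C)(C(C)C)C(C)C | intermediate (not isolated)
18 | (1S,2S,4S,5R,6S)-4-methoxy bis-endo furofuran acetal (full name in step 13) | COc1cc([C@H]2O[C@H](OC)[C@@H]3[C@H]2CO[C@@H]3c2cc(OC)c3c(c2)[C@@H](CO[Si](C)(C)C(C)(C)C)[C@@H](c2ccc(O[Si](C(C)C)(C(C)C)C(C)C)c(OC)c2)O3)ccc1O[Si](C(C)C)(C(C)C)C(C)C | intermediate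
19 | (1S,2S,5S,6S) bis-endo furofuran, tris-silyl ether (full name in step 14) | COc1cc([C@H]2OC[C@@H]3[C@H]2CO[C@@H]3c2cc(OC)c3c(c2)[C@@H](CO[Si](C)(C)C(C)(C)C)[C@@H](c2ccc(O[Si](C(C)C)(C(C)C)C(C)C)c(OC)c2)O3)ccc1O[Si](C(C)C)(C(C)C)C(C)C | intermediate
20 | CNP0303197.1 (full name in step 15) | COc1cc([C@H]2OC[C@@H]3[C@H]2CO[C@@H]3c2cc(OC)c3c(c2)[C@@H](CO)[C@@H](c2ccc(O)c(OC)c2)O3)ccc1O | target

Total step count: 15. Longest linear sequence: 11 steps from vanillin (steps 1, 6, 7, 8, 9, 10, 11, 12, 13, 14, 15).

Steps most likely to fail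

Step 13. The intermolecular acetal exchange may be too slow at −78 °C. Warming would then allow benzylic re-ionisation at C6–O7 and drift of ring B to the exo side, or free triflic acid may consume the enol ether of 7 before exchange. The fallback separates the two events. Setting out from 16 and 7, the acetal is activated under buffered conditions (Me3SiOTf, 2,4,6-collidine, CH2Cl2, 0 °C) as the N-(α-methoxybenzyl)-2,4,6-trimethylpyridinium triflate F1. This salt alkylates the hydroxyl of 7 to give the mixed acetal 17, which is now isolated on base-washed silica. Compound 17 is then cyclised on its own with a substoichiometric charge of Me3SiOTf at −78 °C and quenched cold, returning to the route at 18; the ring closure is then intramolecular and needs no warming.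

Step 14. BF3 may ionise a benzylic C–O bond (C6–O7, C2–O3 or the dihydrobenzofuran C2–O1) in competition with the C4 acetal, giving epimerisation toward the exo or trans series or reductive ring opening. The fallback removes the C4 oxygen without a carbocation at any benzylic centre. Setting out from 18, mild hydrolysis (PPTS, acetone–water, 40 °C) gives the C4 lactol F2. NaBH4 in MeOH at 0 °C reduces its open hydroxy aldehyde form to the diol F3. TsCl in pyridine at 0 °C sulfonylates only the primary hydroxyl to give the primary tosylate F4. NaH in THF then closes the ring by displacement at C4 by the C2 alkoxide, which never breaks the C2–O bond, and the route is rejoined at 19.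

Step 5. The enzyme may discriminate the antipodes too weakly, so that neither fraction reaches useful enantiopurity at acceptable conversion. The fallback is a covalent resolution. Setting out from 6, acylation with (1S)-camphanic chloride (Et3N, DMAP cat., CH2Cl2) gives two diastereomeric esters, the camphanate of the (2S,3S)-alcohol F5 and the camphanate of the (2R,3R)-alcohol F6. These are separated by crystallisation or chromatography, and methanolysis of F5 (K2CO3, MeOH) returns to the route at 7.

Further compounds
F1 | step 13 | 1-{[(2S,3S)-3-(tert-butyldimethylsilyloxymethyl)-7-methoxy-2-(3-methoxy-4-triisopropylsilyloxyphenyl)-2,3-dihydro-1-benzofuran-5-yl](methoxy)methyl}-2,4,6-trimethylpyridinium triflate | COC(c1cc(OC)c2c(c1)[C@@H](CO[Si](C)(C)C(C)(C)C)[C@@H](c1ccc(O[Si](C(C)C)(C(C)C)C(C)C)c(OC)c1)O2)[n+]1c(C)cc(C)cc1C.[O-]S(=O)(=O)C(F)(F)F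
F2 | step 14 | C4 lactol corresponding to 18 (4-hydroxy in place of 4-methoxy, anomer mixture) | COc1cc([C@H]2OC(O)[C@@H]3[C@H]2CO[C@@H]3c2cc(OC)c3c(c2)[C@@H](CO[Si](C)(C)C(C)(C)C)[C@@H](c2ccc(O[Si](C(C)C)(C(C)C)C(C)C)c(OC)c2)O3)ccc1O[Si](C(C)C)(C(C)C)C(C)C
F3 | step 14 | ring-opened diol: tetrahydrofuran C1–C5–C6–O7–C8 kept, C4 as hydroxymethyl on C5, C2 as ring A carbinol on C1, configurations as in 19 | COc1cc([C@@H](O)[C@@H]2CO[C@H](c3cc(OC)c4c(c3)[C@@H](CO[Si](C)(C)C(C)(C)C)[C@@H](c3ccc(O[Si](C(C)C)(C(C)C)C(C)C)c(OC)c3)O4)[C@@H]2CO)ccc1O[Si](C(C)C)(C(C)C)C(C)C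
F4 | step 14 | primary p-toluenesulfonate of F3 (at C4) | COc1cc([C@@H](O)[C@@H]2CO[C@H](c3cc(OC)c4c(c3)[C@@H](CO[Si](C)(C)C(C)(C)C)[C@@H](c3ccc(O[Si](C(C)C)(C(C)C)C(C)C)c(OC)c3)O4)[C@@H]2COS(=O)(=O)c2ccc(C)cc2)ccc1O[Si](C(C)C)(C(C)C)C(C)C
F5 | step 5 | [(2S,3S)-2-(3-methoxy-4-triisopropylsilyloxyphenyl)-2,3-dihydrofuran-3-yl]methyl (1S,4R)-camphanate | COc1cc([C@H]2OC=C[C@H]2COC(=O)[C@@]23CC[C@@](C)(C(=O)O2)C3(C)C)ccc1O[Si](C(C)C)(C(C)C)C(C)C
F6 | step 5 | [(2R,3R)-2-(3-methoxy-4-triisopropylsilyloxyphenyl)-2,3-dihydrofuran-3-yl]methyl (1S,4R)-camphanate | COc1cc([C@@H]2OC=C[C@@H]2COC(=O)[C@@]23CC[C@@](C)(C(=O)O2)C3(C)C)ccc1O[Si](C(C)C)(C(C)C)C(C)C
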